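# Methylarzanol by a malonyl dichloride / silyl enol ether (3+3) pyranone synthesis

## Analysis of the target

Methylarzanol consists of two fully substituted six-membered rings joined through one CH2 group. The heterocycle is a 2-methoxy-4H-pyran-4-one: O1, C2 (OMe), C3 (bridge CH2), C4 (C=O), C5 (methyl), C6 (ethyl). The carbocycle is a phloroacetophenone ring in which the bridge carbon sits between two hydroxyls, and a prenyl group, the third hydroxyl and the acetyl group fill the remaining positions. There is no stereocentre and no stereogenic double bond (the prenyl alkene ends in two methyl groups), so every question is one of constitution: the placement of six substituents on the benzene ring, and the choice between the C2 and the C4 oxygen for the methyl group. The sensitive groups are the prenyl alkene beside phenols (acid closes it to a dimethylchroman or adds HX), the C2 methoxy group (part of a vinylogous ester that acid or nucleophiles cleave to the 4-hydroxy-2-pyranone), and the acylphloroglucinol (an ambident C/O nucleophile, easily oxidised as its phenolate). The synthesis is hard because the bridge joins two different enol-type carbons: a coupling through a one-carbon electrophile would have to tell two nucleophiles apart and would give symmetric dimers as well, and neither ring has a free position for later correction. The plan rests on reading C2, C3 and C4 of the pyranone, with the bridge carbon on C3, as a 2-substituted malonyl unit, and O1, C6 (ethyl) and C5 (methyl) as the enol of the symmetric ketone 3-pentanone. The oxygenated benzene ring with its acetyl group is that of commercially available 2',4',6'-trihydroxyacetophenone.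

## Retrosynthetic reasoning

**18 to 17.** The last cut is at the three aryl O–allyl bonds. The phenols cannot be free earlier, because the acyl chlorides and the methyl donor of the preceding steps would attack them. Allyl ethers are chosen because a palladium-catalysed allyl transfer to an amine removes them under neutral conditions. Protecting groups that come off by hydrogenolysis or by acid would endanger the prenyl alkene and the methoxypyranone.

**17 to 16.** The O–CH3 bond at the C2 oxygen is cut next, which leads to the 4-hydroxy-2-pyranone 16. In the neutral vinylogous acid the lactone carbonyl oxygen is the nucleophilic site, so a hard methyl donor should give the 2-methoxy-4-pyranone and not the 4-methoxy-2-pyranone. The gain is that the ring can be built in its stable hydroxypyranone form.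

**16 to 11 and 13.** The ring is cut at C4–C5 and O1–C2. This is the only cut that separates the malonyl unit (C2 to C4, carrying the bridge carbon) from the enol of ketone 12, and because 12 is symmetric only one regioisomer can arise. The bridge carbon stays bonded to C3 from the start, so the two ring systems are never joined through a one-carbon electrophile. In the forward direction dichloride 11, directly or through ketene 14, must acylate the enol ether carbon of 13 to give 15, and the enol oxygen of 15 must then close onto the second acyl chloride.

**11 to 10 to 9 to 6 and 7.** The two C–Cl bonds go back to diacid 10, and 10 to the dioxanedione 9. The bond between the benzylic carbon and the malonyl carbon is then cut, which leads to aldehyde 6 and Meldrum's acid 7, joined in the forward sense by a reductive alkylation through the arylidene compound 8. This avoids a benzylic halide, which would be unmanageable on so electron-rich a ring, and 7 stops cleanly at monoalkylation.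

**6 to 5 to 3 and 4 to 1.** The O–allyl bonds of 6 lead to triphenol 5, the C–prenyl bond of 5 to aldehyde 3 and prenyl bromide 4, and the formyl C–C bond of 3 to phloroacetophenone 1. Formylation is placed first because it is the one acidic operation of the sequence and should not meet the prenyl alkene. Once the formyl group occupies one ring position, 4 has only a single ring carbon left to alkylate.

**13 to 12.** The O–Si bond is cut, and 13 is the silyl enol ether of 12.

## Alternatives that were turned down

**Alternative 1:** The disconnection is through the benzene ring itself, at C(OH)–C(prenyl) and C(OSi)–C(side chain), and leads to the 3-siloxycyclobutenone A2 and the prenyl-substituted siloxyalkyne A3. In the forward key step, heating A2 with A3 sets off a Danheiser benzannulation (4π ring opening to a vinylketene, (2+2) addition of the alkyne, second 4π opening, 6π closure, tautomerisation) and should give phenol A1. In A1 the three ring oxygens are told apart, the prenyl group is in place, and a three-carbon chain stands where the bridge will be.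
- For it: every substituent of A1 is placed by the connectivity of the partners, and the conditions are neutral.
- Against it: the target needs no differentiation of its three phenols, and the oxygenated ring with its acetyl group can be bought as 1. A2 and A3 each need several steps. After the annulation the acetyl group must still be introduced onto a prenylated arene by an acid-mediated acylation, the chain terminus must be oxidised, and the pyranone must be built by stepwise acylations, with the same O-methylation question at the end.
- Comparison: on regiocontrol of the arene this plan is at least as good as the chosen one, which relies on substitution chemistry of an acylphloroglucinol. The chosen route offers instead a benzene ring that is bought and not built, and it spends its key step on the bridge and the heterocycle, where the difficulty lies, in far fewer steps.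

**Alternative 2:** This is again a (3+3) cut, but through the benzene ring, at the two ring bonds that run from the malonyl carbonyl carbons to the acetyl-bearing carbon and to the unsubstituted carbon. It leads to malonyl dichloride A5, which already carries the methoxypyranone on its CH2 group, and 2,4-bis(trimethylsilyloxy)penta-1,3-diene A6. In the forward key step the terminal carbon of A6 adds to the chlorocarbonyl ketene formed from A5, the central carbon closes on the second acyl chloride, and enolisation gives the acetylphloroglucinol A4. Material that closed through oxygen would have to be rearranged with base.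
- For it: no phenol protecting group is needed, the bridge carbon is likewise carried in on the malonyl carbon, and the route is highly convergent. In protecting-group economy it is better than the chosen route.
- Against it: A5 presupposes that the methoxypyranone has already been made with the bridge and a malonyl unit attached, and its vinylogous ester would have to survive acyl chloride formation and the acid released in the annulation. C-closure is required where O-closure to a 4-hydroxy-2-pyranone is the easier path, and the basic rearrangement that corrects this would endanger the methoxypyranone already present. The prenyl group must then go on last, onto unprotected A4, where O-alkylation and geminal dialkylation compete at the most valuable stage.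
- Comparison: the chosen strategy uses the same bond-forming logic where it works in its favour. The ring that is closed is the heterocycle, for which O-closure is both wanted and preferred, and the capricious prenylation is done at the second step on cheap material. The price is three allyl groups to put on and take off.

**Alternative 3:** The pyranone is cut at C3–C4 and O1–C2 with the roles reversed. C4, C5, C6 and O1 come from propionyl(methyl)ketene A10, released from dioxinone A8, and C2 and C3 come from the ketene dimethyl acetal A9, which carries the bridge and the protected arene. In the forward key step, thermolysis of A8 sets A10 free, which adds across the electron-rich double bond of A9 in a (4+2) sense. Loss of one methoxy group as the alcohol should give A7, identical with compound 17 of the chosen route.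
- For it: the 2-methoxy-4-pyranone comes out directly with the methyl on the right oxygen, so no site-selective methylation is needed and no acid is set free. On these two points it is the stronger plan, and it is one step shorter at the end.
- Against it: A9 is a ketene acetal of an ester that sits in the same molecule as an enolisable aryl methyl ketone, so neither enolate O-alkylation nor elimination from an orthoester is a credible way to make it, and it would be hydrolysed by traces of moisture. The temperature needed to open A8 approaches that at which aryl allyl ethers begin to rearrange, and A10 can dimerise or be intercepted by the ketone and ether oxygens of A9. The union also joins a fully substituted acylketene with a hindered, trisubstituted ketene acetal.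
- Comparison: the chosen route accepts one further step, whose selectivity follows from the known preference of hard methyl donors for the lactone carbonyl oxygen. In return its partners (a malonic acid turned into its dichloride under neutral conditions, and a distillable silyl enol ether) can be made without strong base in the presence of the acetyl group, and they react far below the temperature of a Claisen rearrangement.

Key step: step 8

## Route

Remark: the double-bond geometry of 13 has no consequence, because C5 ends as an sp2 ring carbon; 13 is drawn as the Z isomer that is expected to predominate.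

Abbreviation: Ar = 3-acetyl-5-(3-methylbut-2-en-1-yl)-2,4,6-tris(prop-2-en-1-yloxy)phenyl, numbered from the carbon that carries the bridge CH2. Full names and SMILES are in the compound list.

Step 1
Reactants: 1 2',4',6'-trihydroxyacetophenone
Product: 3 3-acetyl-2,4,6-trihydroxybenzaldehyde, via aryl iminium chloride 2 (not isolated)
Conditions: POCl3 (1.2 equiv), DMF, EtOAc, 0 °C → rt; then H2O, 50 °C
Reagents that add atoms: N,N-dimethylformamide CN(C)C=O; water O
Why: Vilsmeier–Haack formylation; the chloroiminium ion attacks one of the two equivalent free positions of the electron-rich ring, the iminium group of 2 deactivates the ring against a second attack, and hydrolysis gives the aldehyde. It is run before prenylation so that the acid formed never meets the prenyl alkene.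

Step 2
Reactants: 3 3-acetyl-2,4,6-trihydroxybenzaldehyde; 4 prenyl bromide (1-bromo-3-methylbut-2-ene)
Product: 5 3-acetyl-2,4,6-trihydroxy-5-(3-methylbut-2-en-1-yl)benzaldehyde
Conditions: 4 (1.05 equiv), DBU (1.1 equiv), THF, 0 °C → rt
Reagents that add atoms: none
Why: C-alkylation of an acylphloroglucinol phenolate with an allylic bromide; the amidinium phenolate ion pair in THF should react at the only unsubstituted ring carbon, and the formyl group already in place rules out C-prenylation at a second ring CH.

Step 3
Reactants: 5 3-acetyl-2,4,6-trihydroxy-5-(3-methylbut-2-en-1-yl)benzaldehyde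
Product: 6 3-acetyl-5-(3-methylbut-2-en-1-yl)-2,4,6-tris(prop-2-en-1-yloxy)benzaldehyde
Conditions: allyl bromide (4.5 equiv), K2CO3 (5 equiv), DMF, rt → 45 °C
Reagents that add atoms: allyl bromide C=CCBr
Why: Williamson ether synthesis; in a dipolar aprotic solvent the potassium phenolates should react at oxygen, and the excess of reagent with gentle warming is meant to reach the carbonyl-chelated hydroxyls while staying far below the temperature of a Claisen rearrangement.

Step 4
Reactants: 6 3-acetyl-5-(3-methylbut-2-en-1-yl)-2,4,6-tris(prop-2-en-1-yloxy)benzaldehyde; 7 Meldrum's acid (2,2-dimethyl-1,3-dioxane-4,6-dione)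
Product: 9 5-(ArCH2)-2,2-dimethyl-1,3-dioxane-4,6-dione, via arylidene Meldrum's acid 8 (not isolated)
Conditions: Hantzsch ester (diethyl 2,6-dimethyl-1,4-dihydropyridine-3,5-dicarboxylate, 1.1 equiv), L-proline (20 mol %), EtOH, rt
Reagents that add atoms: none
Why: organocatalytic reductive Knoevenagel alkylation; proline-catalysed condensation gives the strongly electrophilic arylidene 8, which takes hydride from the dihydropyridine faster than anything else in the flask, so the reaction stops at the monoalkylated dioxanedione. The doubly ortho-substituted aryl ketone should neither condense nor be reduced.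

Step 5
Reactants: 9 5-(ArCH2)-2,2-dimethyl-1,3-dioxane-4,6-dione
Product: 10 2-(ArCH2)propanedioic acid
Conditions: 2 M aq. HCl, THF, 45 °C
Reagents that add atoms: water O
Why: acid-catalysed hydrolysis of the acylal ring; monosubstituted Meldrum's acids resist base because they form the enolate but open in dilute aqueous acid. At this temperature the malonic acid should not decarboxylate, and a trisubstituted alkene without a free phenol next to it should not be hydrated.

Step 6
Reactants: 10 2-(ArCH2)propanedioic acid
Product: 11 2-(ArCH2)propanedioyl dichloride
Conditions: 1-chloro-N,N,2-trimethylprop-1-en-1-amine (2.2 equiv), CH2Cl2, 0 °C → rt; solution used at once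
Reagents that add atoms: 1-chloro-N,N,2-trimethylprop-1-en-1-amine CC(C)=C(Cl)N(C)C
Why: acyl chloride formation with an α-chloroenamine; each carboxylic acid adds to the keteniminium form of the reagent and collapses to the acyl chloride and a neutral amide, so no free HCl is produced and the prenyl and allyl groups are not exposed to acid.

Step 7
Reactants: 12 3-pentanone
Product: 13 (Z)-trimethyl(pent-2-en-3-yloxy)silane
Conditions: Me3SiOTf (1.1 equiv), Et3N (1.3 equiv), Et2O, 0 °C → rt; distillation
Reagents that add atoms: trimethylsilyl trifluoromethanesulfonate C[Si](C)(C)OS(=O)(=O)C(F)(F)F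
Why: soft enolisation and O-silylation; the amine deprotonates the O-silylated oxocarbenium ion, which should give mainly the Z enol ether, and the minor E isomer leads to the same pyranone.

Step 8
Reactants: 11 2-(ArCH2)propanedioyl dichloride; 13 (Z)-trimethyl(pent-2-en-3-yloxy)silane
Product: 16 3-(ArCH2)-6-ethyl-4-hydroxy-5-methyl-2H-pyran-2-one, via chlorocarbonyl ketene 14 (not isolated), via 4-methyl-3,5-dioxoheptanoyl chloride 15 (not isolated)
Conditions: 13 (1.1 equiv), CH2Cl2–Et2O, −78 °C; then 13 (1.2 equiv), −78 °C → rt; MeOH quench
Reagents that add atoms: none
Why: Dichloride 11 loses HCl from its doubly activated CH to give chlorocarbonyl ketene 14, and the nucleophilic carbon of 13 adds to the ketene carbon (or directly to an acyl chloride carbon of 11, which leads to the same intermediate); loss of Me3SiCl gives the β,δ-diketo acyl chloride 15 and forms C4–C5. Intermediate 15 enolises towards C5, the carbon between its two ketones, and the enol oxygen on C6 attacks the remaining acyl chloride in a 6-exo-trig O-acylation that forms O1–C2; tautomerisation gives the aromatic 4-hydroxy-2-pyranone. The closest known reaction type is the condensation of malonyl dichlorides or chlorocarbonyl ketenes with ketones and silyl enol ethers to 4-hydroxy-2-pyranones. No stereocentre is created: the sp3 centres of 15 are flattened on aromatisation and the geometry of 13 is erased. The step needs C-acylation before O-closure, which the soft silyl enol ether carbon secures, and O-closure in preference to C-closure onto the ethyl CH2, which follows because only the enol towards C5 is populated; as 12 is symmetric, a single regioisomer is possible. The HCl lost in the ring closure should be taken up by the second portion of 13, which is cleaved to 12 and Me3SiCl, so that it does not add to the prenyl alkene. The flanking allyloxy oxygens are much poorer nucleophiles than 13, and the low temperature with 13 present from the outset is meant to keep them from capturing 14 or an acyl chloride intramolecularly.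

Step 9
Reactants: 16 3-(ArCH2)-6-ethyl-4-hydroxy-5-methyl-2H-pyran-2-one
Product: 17 3-(ArCH2)-6-ethyl-2-methoxy-5-methyl-4H-pyran-4-one (tri-O-allyl methylarzanol)
Conditions: MeOTf (1.3 equiv), 2,6-di-tert-butyl-4-methylpyridine (1.5 equiv), CH2Cl2, 0 °C → rt; aq. NaHCO3
Reagents that add atoms: methyl trifluoromethanesulfonate COS(=O)(=O)C(F)(F)F
Why: O-methylation of a 4-hydroxy-2-pyranone at the lactone carbonyl oxygen by a hard methyl donor; the neutral vinylogous acid reacts through its carbonyl oxygen to give a 2-methoxy-4-hydroxypyrylium ion, which the hindered pyridine deprotonates to the 2-methoxy-4-pyranone. The base is too weak and too hindered to generate the ambident pyranone anion (which would react at the C4 oxygen), and it keeps the sulfonic acid away from the prenyl group.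

Step 10
Reactants: 17 3-(ArCH2)-6-ethyl-2-methoxy-5-methyl-4H-pyran-4-one
Product: 18 methylarzanol
Conditions: Pd(PPh3)4 (10 mol %), morpholine (10 equiv), THF, rt, degassed
Reagents that add atoms: none
Why: Tsuji–Trost-type deallylation; zerovalent palladium ionises each aryl allyl ether to a π-allyl complex and a phenolate, and the amine captures the allyl group irreversibly. The C-prenyl group and the methoxypyranone cannot be ionised in this way, and no acid is present.

## Compound list

1 | 2',4',6'-trihydroxyacetophenone | CC(=O)c1c(O)cc(O)cc1O | starting material
2 | N-[(3-acetyl-2,4,6-trihydroxyphenyl)methylidene]-N-methylmethanaminium chloride | C[N+](C)=Cc1c(O)cc(O)c(C(C)=O)c1O.[Cl-] | intermediate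
3 | 3-acetyl-2,4,6-trihydroxybenzaldehyde | CC(=O)c1c(O)cc(O)c(C=O)c1O | intermediate
4 | prenyl bromide (1-bromo-3-methylbut-2-ene) | CC(C)=CCBr | starting material
5 | 3-acetyl-2,4,6-trihydroxy-5-(3-methylbut-2-en-1-yl)benzaldehyde | CC(=O)c1c(O)c(CC=C(C)C)c(O)c(C=O)c1O | intermediate
6 | 3-acetyl-5-(3-methylbut-2-en-1-yl)-2,4,6-tris(prop-2-en-1-yloxy)benzaldehyde | CC(=O)c1c(OCC=C)c(CC=C(C)C)c(OCC=C)c(C=O)c1OCC=C | intermediate
7 | Meldrum's acid (2,2-dimethyl-1,3-dioxane-4,6-dione) | CC1(C)OC(=O)CC(=O)O1 | starting material
8 | 5-{[3-acetyl-5-(3-methylbut-2-en-1-yl)-2,4,6-tris(prop-2-en-1-yloxy)phenyl]methylidene}-2,2-dimethyl-1,3-dioxane-4,6-dione | CC(=O)c1c(OCC=C)c(CC=C(C)C)c(OCC=C)c(C=C2C(=O)OC(C)(C)OC2=O)c1OCC=C | intermediate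
9 | 5-{[3-acetyl-5-(3-methylbut-2-en-1-yl)-2,4,6-tris(prop-2-en-1-yloxy)phenyl]methyl}-2,2-dimethyl-1,3-dioxane-4,6-dione | CC(=O)c1c(OCC=C)c(CC=C(C)C)c(OCC=C)c(CC2C(=O)OC(C)(C)OC2=O)c1OCC=C | intermediate
10 | 2-{[3-acetyl-5-(3-methylbut-2-en-1-yl)-2,4,6-tris(prop-2-en-1-yloxy)phenyl]methyl}propanedioic acid | CC(=O)c1c(OCC=C)c(CC=C(C)C)c(OCC=C)c(CC(C(=O)O)C(=O)O)c1OCC=C | intermediate
11 | 2-{[3-acetyl-5-(3-methylbut-2-en-1-yl)-2,4,6-tris(prop-2-en-1-yloxy)phenyl]methyl}propanedioyl dichloride | O=C(Cl)C(Cc1c(OCC=C)c(CC=C(C)C)c(OCC=C)c(C(C)=O)c1OCC=C)C(=O)Cl | intermediate
12 | 3-pentanone | CCC(=O)CC | starting material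
13 | (Z)-trimethyl(pent-2-en-3-yloxy)silane | C/C=C(/CC)O[Si](C)(C)C | intermediate
14 | 2-{[3-acetyl-5-(3-methylbut-2-en-1-yl)-2,4,6-tris(prop-2-en-1-yloxy)phenyl]methyl}-3-oxoprop-2-enoyl chloride (chlorocarbonyl ketene) | O=C=C(Cc1c(OCC=C)c(CC=C(C)C)c(OCC=C)c(C(C)=O)c1OCC=C)C(=O)Cl | intermediate
15 | 2-{[3-acetyl-5-(3-methylbut-2-en-1-yl)-2,4,6-tris(prop-2-en-1-yloxy)phenyl]methyl}-4-methyl-3,5-dioxoheptanoyl chloride (mixture of diastereomers and enol forms) | CCC(=O)C(C)C(=O)C(Cc1c(OCC=C)c(CC=C(C)C)c(OCC=C)c(C(C)=O)c1OCC=C)C(=O)Cl | intermediate
16 | 3-{[3-acetyl-5-(3-methylbut-2-en-1-yl)-2,4,6-tris(prop-2-en-1-yloxy)phenyl]methyl}-6-ethyl-4-hydroxy-5-methyl-2H-pyran-2-one | CCC1=C(C)C(O)=C(Cc2c(OCC=C)c(CC=C(C)C)c(OCC=C)c(C(C)=O)c2OCC=C)C(=O)O1 | intermediate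
17 | 3-{[3-acetyl-5-(3-methylbut-2-en-1-yl)-2,4,6-tris(prop-2-en-1-yloxy)phenyl]methyl}-6-ethyl-2-methoxy-5-methyl-4H-pyran-4-one | CCc1oc(OC)c(Cc2c(OCC=C)c(CC=C(C)C)c(OCC=C)c(C(C)=O)c2OCC=C)c(=O)c1C | intermediate
18 | methylarzanol, 3-{[3-acetyl-2,4,6-trihydroxy-5-(3-methylbut-2-en-1-yl)phenyl]methyl}-6-ethyl-2-methoxy-5-methyl-4H-pyran-4-one | CCc1oc(OC)c(Cc2c(O)c(CC=C(C)C)c(O)c(C(C)=O)c2O)c(=O)c1C | target

## Step count and least certain steps

Total step count: 10. Longest linear sequence: 9 steps (steps 1 to 6 and 8 to 10, from 1); step 7 is a one-step side branch.

**Step 8 (key step).** Two things are most likely to go wrong. First, ketene 14 or an acyl chloride may be captured intramolecularly by one of the two allyloxy oxygens next to the bridge (lactonisation with loss of the allyl group, or a ketene-Claisen shift), because these oxygens sit six atoms away and are twisted out of conjugation. Second, HCl may add to the prenyl alkene if the enol ether does not intercept it in time; a second intermolecular acylation before ring closure is a lesser concern. The fallback sets out from 9 and returns at 16. Heating 9 in methanol opens the dioxanedione to the malonic acid monomethyl ester F1. 1-Chloro-N,N,2-trimethylprop-1-en-1-amine converts it into the ester acyl chloride F2. F2 acylates the lithium enolate of 12 (LiN(iPr)2, THF, −78 °C, two equivalents of enolate) at carbon to give the β,δ-diketo ester F3. DBU in toluene at 80 °C then lactonises F3 to 16. This stepwise Claisen/lactonisation sequence has only one acyl chloride in the molecule, meets it with a far stronger nucleophile, and sets no HCl free beside the prenyl group.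

**Step 9.** The risk is methylation at the C4 oxygen (giving the 4-methoxy-2-pyranone) if the pyranone reacts as its anion, and acid-induced cyclisation or addition at the prenyl group if the sulfonic acid is not fully buffered. The fallback sets out from 9 and follows the fallback of step 8 as far as the diketo ester F3. Instead of the basic lactonisation, F3 is cyclised under dehydrating conditions (PPh3, CCl4, THF, rt), a known way from β,δ-diketo methyl esters to 2-methoxy-4-pyranones in which water and not the methoxy group is lost. This returns to the route at 17 with the methyl group already on the C2 oxygen and makes no compound beyond F1 to F3.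

**Step 5.** The risk is that the acid needed to open the acylal also hydrates the prenyl alkene, or that the malonic acid loses CO2 if the mixture is heated further to force conversion. The fallback sets out from 6 and returns at 10. Knoevenagel condensation with dimethyl malonate (piperidine, AcOH, toluene, reflux with removal of water) gives the arylidene malonate F4. Conjugate reduction with NaBH4 (MeOH–THF, 0 °C) gives the dimethyl malonate F5. Saponification with LiOH (THF–MeOH–H2O, rt) and acidification at 0 °C give 10 without any acidic step.

**Step 2.** The risk is O-prenylation and a second alkylation at an already substituted ring carbon with loss of aromaticity, together with low conversion, because the phenolate of a diacylphloroglucinol is a weak nucleophile. The fallback sets out from 1 and returns at 5. Phloroacetophenone 1, the more nucleophilic substrate for which this C-prenylation is established, is prenylated with 4 (DBU, THF) to 2,4,6-trihydroxy-3-prenylacetophenone F6. F6 is then formylated at its last free ring position by the Vilsmeier–Haack reaction with buffered hydrolysis (aq. NaOAc).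

**Step 10.** The risk is transfer of the allyl groups to ring carbons of the liberated phloroglucinol phenolate (dearomatising C-allylation) in competition with the amine, incomplete cleavage of three hindered ethers, and attack of the amine on the methoxypyranone. The fallback sets out from 17 and returns at 18. The allyl ethers are isomerised with [Ir(cod)(PMePh2)2]PF6 (activated with H2, THF, rt) to the tris(propenyl) ether F7, whose enol ethers are hydrolysed by very dilute acid (0.1 M HCl, acetone–H2O, rt). This approach generates no π-allyl electrophile and uses no amine.

## Further compounds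

F1 | step 8 | 2-{[3-acetyl-5-(3-methylbut-2-en-1-yl)-2,4,6-tris(prop-2-en-1-yloxy)phenyl]methyl}-3-methoxy-3-oxopropanoic acid | COC(=O)C(Cc1c(OCC=C)c(CC=C(C)C)c(OCC=C)c(C(C)=O)c1OCC=C)C(=O)O
F2 | step 8 | methyl 2-{[3-acetyl-5-(3-methylbut-2-en-1-yl)-2,4,6-tris(prop-2-en-1-yloxy)phenyl]methyl}-3-chloro-3-oxopropanoate | COC(=O)C(Cc1c(OCC=C)c(CC=C(C)C)c(OCC=C)c(C(C)=O)c1OCC=C)C(=O)Cl
F3 | step 8 | methyl 2-{[3-acetyl-5-(3-methylbut-2-en-1-yl)-2,4,6-tris(prop-2-en-1-yloxy)phenyl]methyl}-4-methyl-3,5-dioxoheptanoate | CCC(=O)C(C)C(=O)C(Cc1c(OCC=C)c(CC=C(C)C)c(OCC=C)c(C(C)=O)c1OCC=C)C(=O)OC
F0 | step 9 | none | none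
F4 | step 5 | dimethyl 2-{[3-acetyl-5-(3-methylbut-2-en-1-yl)-2,4,6-tris(prop-2-en-1-yloxy)phenyl]methylidene}propanedioate | COC(=O)C(=Cc1c(OCC=C)c(CC=C(C)C)c(OCC=C)c(C(C)=O)c1OCC=C)C(=O)OC
F5 | step 5 | dimethyl 2-{[3-acetyl-5-(3-methylbut-2-en-1-yl)-2,4,6-tris(prop-2-en-1-yloxy)phenyl]methyl}propanedioate | COC(=O)C(Cc1c(OCC=C)c(CC=C(C)C)c(OCC=C)c(C(C)=O)c1OCC=C)C(=O)OC
F6 | step 2 | 1-[2,4,6-trihydroxy-3-(3-methylbut-2-en-1-yl)phenyl]ethan-1-one | CC(=O)c1c(O)cc(O)c(CC=C(C)C)c1O
F7 | step 10 | 3-({3-acetyl-5-(3-methylbut-2-en-1-yl)-2,4,6-tris[(1E)-prop-1-en-1-yloxy]phenyl}methyl)-6-ethyl-2-methoxy-5-methyl-4H-pyran-4-one | CCc1oc(OC)c(Cc2c(O/C=C/C)c(CC=C(C)C)c(O/C=C/C)c(C(C)=O)c2O/C=C/C)c(=O)c1C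
A1 | alternative 1 | 4-[3-(tert-butyldimethylsilyloxy)propyl]-2-(3-methylbut-2-enyl)-3,5-bis(triisopropylsilyloxy)phenol | CC(C)=CCc1c(O)cc(O[Si](C(C)C)(C(C)C)C(C)C)c(CCCO[Si](C)(C)C(C)(C)C)c1O[Si](C(C)C)(C(C)C)C(C)C
A2 | alternative 1 | 2-[3-(tert-butyldimethylsilyloxy)propyl]-3-(triisopropylsilyloxy)cyclobut-2-en-1-one | O=C1CC(O[Si](C(C)C)(C(C)C)C(C)C)=C1CCCO[Si](C)(C)C(C)(C)C
A3 | alternative 1 | triisopropyl[(5-methylhex-4-en-1-yn-1-yl)oxy]silane | CC(C)=CCC#CO[Si](C(C)C)(C(C)C)C(C)C
A4 | alternative 2 | 3-[(3-acetyl-2,4,6-trihydroxyphenyl)methyl]-6-ethyl-2-methoxy-5-methylpyran-4-one | CCc1oc(OC)c(Cc2c(O)cc(O)c(C(C)=O)c2O)c(=O)c1C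
A5 | alternative 2 | 2-[(6-ethyl-2-methoxy-5-methyl-4-oxo-4H-pyran-3-yl)methyl]propanedioyl dichloride | O=C(Cl)C(Cc1c(OC)oc(CC)c(C)c1=O)C(=O)Cl
A6 | alternative 2 | (3Z)-2,4-bis(trimethylsilyloxy)penta-1,3-diene | C=C(O[Si](C)(C)C)/C=C(/C)O[Si](C)(C)C
A7 | alternative 3 | tri-O-allyl methylarzanol (identical with 17) | CCc1oc(OC)c(Cc2c(OCC=C)c(CC=C(C)C)c(OCC=C)c(C(C)=O)c2OCC=C)c(=O)c1C
A8 | alternative 3 | 6-ethyl-2,2,5-trimethyl-4H-1,3-dioxin-4-one | CCC1=C(C)C(=O)OC(C)(C)O1
A9 | alternative 3 | 1-[3-(3,3-dimethoxyprop-2-en-1-yl)-5-(3-methylbut-2-en-1-yl)-2,4,6-tris(prop-2-en-1-yloxy)phenyl]ethan-1-one | COC(OC)=CCc1c(OCC=C)c(CC=C(C)C)c(OCC=C)c(C(C)=O)c1OCC=C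
A10 | alternative 3 | propionyl(methyl)ketene (2-methyl-1-oxopent-1-en-3-one) | CCC(=O)C(C)=C=O
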